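**Retrosynthetic overview**
- The quinone is unmasked last by oxidative demethylation of a hydroquinone dimethyl ether; the six-membered ring is never built, it is carried through from trimethylhydroquinone.
- The C1'–C2' bond comes from a 2,5-dimethoxy-3,4,6-trimethylbenzyl Grignard reagent opening an (R)-2-methyl-2-alkyloxirane at its CH2 end.
- The oxirane comes from an (R)-1,2-diol, which comes from a 5,5-disubstituted Seebach dioxolanone by hydride reduction.
- Key bond C3'–C4': aldol addition of the (S)-lactic acid-derived dioxolanone enolate to a C16 aldehyde sets the quaternary carbinol centre (3'R); the extra OH is then removed.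
- The C16 aldehyde (7'R, 11'R) comes from natural phytol by ozonolysis and Baeyer–Villiger oxidation. Only two temporary rings are formed: the dioxolanone (step 5) and the oxirane (step 10), both opened later.

Assumption: commercial natural phytol is the (2E,7R,11R) isomer and lactic acid is used as the anhydrous (S)-acid.

**Step 1**
Reactants: 1 phytol [(2E,7R,11R)-3,7,11,15-tetramethylhexadec-2-en-1-ol]
Product: 3 (6R,10R)-6,10,14-trimethylpentadecan-2-one, via secondary ozonide 2 (not isolated)
Conditions: O3, CH2Cl2, −78 °C; then PPh3, −78 °C → rt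
Reagents that add atoms: ozone [O-][O+]=O
Why: Criegee ozonolysis cleaves the only C=C bond and reductive work-up gives the methyl ketone, with the remote 6R and 10R centres untouched.

**Step 2**
Reactants: 3 (6R,10R)-6,10,14-trimethylpentadecan-2-one
Product: 4 (4R,8R)-4,8,12-trimethyltridecyl acetate
Conditions: mCPBA (2 equiv), TFA (1 equiv), CH2Cl2, rt, dark, 24 h
Reagents that add atoms: mCPBA OOC(=O)c1cccc(Cl)c1
Why: Baeyer–Villiger oxidation in which the primary alkyl group migrates in preference to methyl, giving the acetate of the C16 alcohol.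

**Step 3**
Reactants: 4 (4R,8R)-4,8,12-trimethyltridecyl acetate
Product: 5 (4R,8R)-4,8,12-trimethyltridecan-1-ol
Conditions: K2CO3 (0.2 equiv), MeOH, rt
Reagents that add atoms: none
Why: Base-catalysed transesterification (methanolysis) frees the primary alcohol.

**Step 4**
Reactants: 5 (4R,8R)-4,8,12-trimethyltridecan-1-ol
Product: 6 (4R,8R)-4,8,12-trimethyltridecanal
Conditions: TEMPO (10 mol %), PhI(OAc)2 (1.1 equiv), CH2Cl2, rt
Reagents that add atoms: none
Why: TEMPO/oxoammonium oxidation stops at the aldehyde, and the nearest stereocentre is gamma to the carbonyl so it cannot epimerise.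

**Step 5**
Reactants: 7 (S)-lactic acid
Product: 8 (2S,5S)-2-tert-butyl-5-methyl-1,3-dioxolan-4-one
Conditions: t-BuCHO, TsOH (cat.), H2SO4 (cat.), pentane, reflux (Dean–Stark); recrystallise from pentane/Et2O at −78 °C
Reagents that add atoms: pivalaldehyde CC(C)(C)C=O
Why: Acid-catalysed acetalisation (Seebach self-regeneration of stereocentres) gives the cis acetal as the major isomer, purified by crystallisation, so the lactate chirality is stored in the new acetal centre C2.

**Step 6**
Reactants: 8 (2S,5S)-2-tert-butyl-5-methyl-1,3-dioxolan-4-one; 6 (4R,8R)-4,8,12-trimethyltridecanal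
Product: 10 (2S,5R)-2-tert-butyl-5-[(1RS,4R,8R)-1-hydroxy-4,8,12-trimethyltridecyl]-5-methyl-1,3-dioxolan-4-one, via lithium enolate 9 (not isolated)
Conditions: LDA (1.05 equiv, commercial solution), THF, −78 °C, 20 min; 6 (0.85 equiv), −78 °C, 1 h; AcOH quench at −78 °C
Reagents that add atoms: none
Why: Intermolecular lithium-enolate aldol addition in which the aldehyde attacks the planar enolate anti to the tert-butyl group, setting the quaternary centre (future C3', R) with high selectivity, while the carbinol centre forms as a mixture that is removed in step 8.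

**Step 7**
Reactants: 10 (2S,5R)-2-tert-butyl-5-[(1RS,4R,8R)-1-hydroxy-4,8,12-trimethyltridecyl]-5-methyl-1,3-dioxolan-4-one
Product: 11 O-[(1RS,4R,8R)-1-[(2S,4R)-2-tert-butyl-4-methyl-5-oxo-1,3-dioxolan-4-yl]-4,8,12-trimethyltridecyl] O-phenyl carbonothioate
Conditions: PhOC(S)Cl (1.5 equiv), pyridine (3 equiv), DMAP (cat.), CH2Cl2, 0 °C → rt
Reagents that add atoms: O-phenyl chlorothionoformate S=C(Cl)Oc1ccccc1
Why: Thioacylation of the secondary alcohol (first half of the Barton–McCombie deoxygenation) under a mild base that does not provoke retro-aldol cleavage.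

**Step 8**
Reactants: 11 O-phenyl thionocarbonate of 10
Product: 12 (2S,5R)-2-tert-butyl-5-methyl-5-[(4R,8R)-4,8,12-trimethyltridecyl]-1,3-dioxolan-4-one
Conditions: Bu3SnH (1.5 equiv, ≥0.2 M), AIBN (cat.), toluene, 100 °C; KF work-up; chromatography (removes any minor C5 epimer)
Reagents that add atoms: none
Why: Barton–McCombie radical deoxygenation replaces the C–O bond by C–H and erases the mixed carbinol centre without touching the quaternary centre.

**Step 9**
Reactants: 12 (2S,5R)-2-tert-butyl-5-methyl-5-[(4R,8R)-4,8,12-trimethyltridecyl]-1,3-dioxolan-4-one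
Product: 13 (2R,6R,10R)-2,6,10,14-tetramethylpentadecane-1,2-diol
Conditions: LiAlH4 (excess), THF, 0 °C → reflux; H2O work-up
Reagents that add atoms: none
Why: Hydride reduction of the lactone-acetal liberates the 1,2-diol (the released pivalaldehyde is reduced to neopentyl alcohol), and the tertiary centre is not a reacting atom.

**Step 10**
Reactants: 13 (2R,6R,10R)-2,6,10,14-tetramethylpentadecane-1,2-diol
Product: 15 (2R)-2-methyl-2-[(4R,8R)-4,8,12-trimethyltridecyl]oxirane, via primary monotosylate 14 (not isolated)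
Conditions: TsCl (1.1 equiv), Et3N, DMAP (cat.), CH2Cl2, 0 °C; then K2CO3, MeOH, rt
Reagents that add atoms: none
Why: Selective sulfonylation of the primary OH followed by intramolecular Williamson (SN2) closure at the primary carbon keeps the tertiary centre's configuration.

**Step 11**
Reactants: 16 2,3,5-trimethylhydroquinone
Product: 17 1,4-dimethoxy-2,3,5-trimethylbenzene
Conditions: Me2SO4 (2.5 equiv), K2CO3, acetone, reflux, N2
Reagents that add atoms: dimethyl sulfate COS(=O)(=O)OC
Why: Williamson O-methylation of both phenols protects the hydroquinone against premature oxidation.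

**Step 12**
Reactants: 17 1,4-dimethoxy-2,3,5-trimethylbenzene
Product: 18 1-(chloromethyl)-2,5-dimethoxy-3,4,6-trimethylbenzene
Conditions: (CH2O)n, conc. HCl, HCl (g), 1,4-dioxane, 60 °C
Reagents that add atoms: formaldehyde (as paraformaldehyde) C=O; hydrogen chloride Cl
Why: Blanc chloromethylation (electrophilic aromatic substitution) at the only free position of the electron-rich ring.

**Step 13**
Reactants: 18 1-(chloromethyl)-2,5-dimethoxy-3,4,6-trimethylbenzene; 15 (2R)-2-methyl-2-[(4R,8R)-4,8,12-trimethyltridecyl]oxirane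
Product: 20 (3R,7R,11R)-1-(2,5-dimethoxy-3,4,6-trimethylphenyl)-3,7,11,15-tetramethylhexadecan-3-ol, via benzylic Grignard reagent 19 (not isolated)
Conditions: Mg (3 equiv), THF, 0 °C, slow addition of 18 (2 equiv); then CuI (10 mol %), 15 (1 equiv), −30 °C → rt; aq NH4Cl
Reagents that add atoms: none
Why: Grignard formation followed by Cu(I)-catalysed SN2 opening of the 2,2-disubstituted epoxide at its CH2 terminus (the benzylmagnesium chloride/isobutylene oxide reaction type) leaves the tertiary carbinol centre untouched.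

**Step 14**
Reactants: 20 (3R,7R,11R)-1-(2,5-dimethoxy-3,4,6-trimethylphenyl)-3,7,11,15-tetramethylhexadecan-3-ol
Product: 21 tocopherylquinone [2-[(3R,7R,11R)-3-hydroxy-3,7,11,15-tetramethylhexadecyl]-3,5,6-trimethylcyclohexa-2,5-diene-1,4-dione]
Conditions: CAN (2.5 equiv), MeCN/H2O (3:1), 0 °C, 30 min
Reagents that add atoms: water O
Why: CAN oxidative demethylation converts the p-dimethoxyarene into the p-quinone, and any cyclic tocopherone-type ketal formed through the tertiary OH hydrolyses to the same quinone in the acidic medium.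

**Compound list**
1 | phytol, (2E,7R,11R)-3,7,11,15-tetramethylhexadec-2-en-1-ol | OC/C=C(\C)CCC[C@H](C)CCC[C@H](C)CCCC(C)C | starting material
2 | secondary ozonide, [5-methyl-5-[(4R,8R)-4,8,12-trimethyltridecyl]-1,2,4-trioxolan-3-yl]methanol (diastereomer mixture) | CC1(CCC[C@H](C)CCC[C@H](C)CCCC(C)C)OOC(CO)O1 | intermediate
3 | (6R,10R)-6,10,14-trimethylpentadecan-2-one | CC(=O)CCC[C@H](C)CCC[C@H](C)CCCC(C)C | intermediate
4 | (4R,8R)-4,8,12-trimethyltridecyl acetate | CC(=O)OCCC[C@H](C)CCC[C@H](C)CCCC(C)C | intermediate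
5 | (4R,8R)-4,8,12-trimethyltridecan-1-ol | OCCC[C@H](C)CCC[C@H](C)CCCC(C)C | intermediate
6 | (4R,8R)-4,8,12-trimethyltridecanal | O=CCC[C@H](C)CCC[C@H](C)CCCC(C)C | intermediate
7 | (S)-lactic acid | C[C@H](O)C(=O)O | starting material
8 | (2S,5S)-2-tert-butyl-5-methyl-1,3-dioxolan-4-one (cis) | C[C@@H]1O[C@H](C(C)(C)C)OC1=O | intermediate
9 | lithium enolate, lithium (2S)-2-tert-butyl-5-methyl-1,3-dioxol-4-olate | CC1=C(O[Li])O[C@@H](C(C)(C)C)O1 | intermediate
10 | (2S,5R)-2-tert-butyl-5-[(1RS,4R,8R)-1-hydroxy-4,8,12-trimethyltridecyl]-5-methyl-1,3-dioxolan-4-one | C[C@]1(C(O)CC[C@H](C)CCC[C@H](C)CCCC(C)C)O[C@H](C(C)(C)C)OC1=O | intermediate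
11 | O-[(1RS,4R,8R)-1-[(2S,4R)-2-tert-butyl-4-methyl-5-oxo-1,3-dioxolan-4-yl]-4,8,12-trimethyltridecyl] O-phenyl carbonothioate | C[C@]1(C(OC(=S)Oc2ccccc2)CC[C@H](C)CCC[C@H](C)CCCC(C)C)O[C@H](C(C)(C)C)OC1=O | intermediate
12 | (2S,5R)-2-tert-butyl-5-methyl-5-[(4R,8R)-4,8,12-trimethyltridecyl]-1,3-dioxolan-4-one | C[C@]1(CCC[C@H](C)CCC[C@H](C)CCCC(C)C)O[C@H](C(C)(C)C)OC1=O | intermediate
13 | (2R,6R,10R)-2,6,10,14-tetramethylpentadecane-1,2-diol | OC[C@](C)(O)CCC[C@H](C)CCC[C@H](C)CCCC(C)C | intermediate
14 | primary monotosylate, (2R,6R,10R)-2-hydroxy-2,6,10,14-tetramethylpentadecyl 4-methylbenzenesulfonate | Cc1ccc(cc1)S(=O)(=O)OC[C@](C)(O)CCC[C@H](C)CCC[C@H](C)CCCC(C)C | intermediate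
15 | (2R)-2-methyl-2-[(4R,8R)-4,8,12-trimethyltridecyl]oxirane | C[C@@]1(CCC[C@H](C)CCC[C@H](C)CCCC(C)C)CO1 | intermediate
16 | 2,3,5-trimethylhydroquinone | Cc1cc(O)c(C)c(C)c1O | starting material
17 | 1,4-dimethoxy-2,3,5-trimethylbenzene | COc1cc(C)c(OC)c(C)c1C | intermediate
18 | 1-(chloromethyl)-2,5-dimethoxy-3,4,6-trimethylbenzene | COc1c(C)c(C)c(OC)c(CCl)c1C | intermediate
19 | benzylic Grignard reagent, (2,5-dimethoxy-3,4,6-trimethylbenzyl)magnesium chloride | COc1c(C)c(C)c(OC)c(C[Mg]Cl)c1C | intermediate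
20 | (3R,7R,11R)-1-(2,5-dimethoxy-3,4,6-trimethylphenyl)-3,7,11,15-tetramethylhexadecan-3-ol | COc1c(C)c(C)c(OC)c(CC[C@](C)(O)CCC[C@H](C)CCC[C@H](C)CCCC(C)C)c1C | intermediate
21 | tocopherylquinone, 2-[(3R,7R,11R)-3-hydroxy-3,7,11,15-tetramethylhexadecyl]-3,5,6-trimethylcyclohexa-2,5-diene-1,4-dione | CC1=C(C)C(=O)C(CC[C@](C)(O)CCC[C@H](C)CCC[C@H](C)CCCC(C)C)=C(C)C1=O | target

**Totals**
Total step count: 14. Longest linear sequence: 11 steps (1, 2, 3, 4, 6, 7, 8, 9, 10, 13, 14, from phytol 1).

**Three steps most likely to fail**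

Step 6 (aldol addition). Enolate 9 decomposes above about −40 °C and the hindered aldolate can revert, so conversion may be poor. The fallback is an irreversible acylation followed by reduction; it sets out from aldehyde 6 and comes back at 10. Aldehyde 6 is oxidised (NaClO2, NaH2PO4, 2-methyl-2-butene, t-BuOH/H2O) to (4R,8R)-4,8,12-trimethyltridecanoic acid F1, which oxalyl chloride/cat. DMF converts into (4R,8R)-4,8,12-trimethyltridecanoyl chloride F2. Crossed Claisen-type C-acylation of enolate 9 (2 equiv, THF, −78 °C, attack again anti to the tert-butyl group) gives (2S,5R)-2-tert-butyl-5-methyl-5-[(4R,8R)-4,8,12-trimethyltridecanoyl]-1,3-dioxolan-4-one F3. NaBH4 (THF/MeOH, −40 °C) reduces the ketone and returns the epimeric carbinols 10.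

Step 7 (thioacylation of the neopentyl-type secondary alcohol, and with it the radical step 8). If the hindered alcohol resists thioacylation or the tin step is inefficient, the fallback removes the oxygen by elimination and hydrogenation; it sets out from 10 and comes back at 12. Burgess reagent (benzene, 50 °C) effects syn-elimination, which can only go towards the chain CH2 because the other neighbour is quaternary, and gives (2S,5R)-2-tert-butyl-5-methyl-5-[(1E,4R,8R)-4,8,12-trimethyltridec-1-en-1-yl]-1,3-dioxolan-4-one F4. Hydrogenation over PtO2 (H2, EtOAc, rt) saturates the alkene and delivers 12.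

Step 13 (benzylic Grignard formation and epoxide opening). Wurtz homocoupling of the electron-rich benzyl chloride or Lewis-acid rearrangement of the epoxide may erode the yield. The fallback uses a sulfone-stabilised carbanion; it sets out from 18 and comes back at 20. Chloride 18 and PhSO2Na (DMF, 60 °C) give 1-[(benzenesulfonyl)methyl]-2,5-dimethoxy-3,4,6-trimethylbenzene F5. Its lithio derivative (n-BuLi, THF/DMPU, −78 °C) opens epoxide 15 at the CH2 terminus (−78 °C → rt) to give (1RS,3R,7R,11R)-1-(benzenesulfonyl)-1-(2,5-dimethoxy-3,4,6-trimethylphenyl)-3,7,11,15-tetramethylhexadecan-3-ol F6. Reductive desulfonylation (6 % Na/Hg, Na2HPO4, MeOH, −20 °C) gives 20.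

**Further compounds**
F1 | step 6 | (4R,8R)-4,8,12-trimethyltridecanoic acid | OC(=O)CC[C@H](C)CCC[C@H](C)CCCC(C)C
F2 | step 6 | (4R,8R)-4,8,12-trimethyltridecanoyl chloride | ClC(=O)CC[C@H](C)CCC[C@H](C)CCCC(C)C
F3 | step 6 | (2S,5R)-2-tert-butyl-5-methyl-5-[(4R,8R)-4,8,12-trimethyltridecanoyl]-1,3-dioxolan-4-one | C[C@]1(C(=O)CC[C@H](C)CCC[C@H](C)CCCC(C)C)O[C@H](C(C)(C)C)OC1=O
F4 | step 7 | (2S,5R)-2-tert-butyl-5-methyl-5-[(1E,4R,8R)-4,8,12-trimethyltridec-1-en-1-yl]-1,3-dioxolan-4-one | C[C@]1(/C=C/C[C@H](C)CCC[C@H](C)CCCC(C)C)O[C@H](C(C)(C)C)OC1=O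
F5 | step 13 | 1-[(benzenesulfonyl)methyl]-2,5-dimethoxy-3,4,6-trimethylbenzene | COc1c(C)c(C)c(OC)c(CS(=O)(=O)c2ccccc2)c1C
F6 | step 13 | (1RS,3R,7R,11R)-1-(benzenesulfonyl)-1-(2,5-dimethoxy-3,4,6-trimethylphenyl)-3,7,11,15-tetramethylhexadecan-3-ol | COc1c(C)c(C)c(OC)c(C(C[C@](C)(O)CCC[C@H](C)CCC[C@H](C)CCCC(C)C)S(=O)(=O)c2ccccc2)c1C
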